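**Retrosynthetic overview**
1. Target 11 ⇒ 10 (N(4)-Boc, bis-O-methyl ether) by one global Lewis-acid deprotection.
2. 10 ⇒ bis(bromoacetamide) 6 + two benzylic ylides 8. Both Cα–Cβ bonds are cut with inverted polarity: the amide α-carbon is the electrophile (enolonium equivalent) and the benzylic carbon is the carbanion. Loss of PPh3 after alkylation gives both (E)-alkenes.
3. 6 ⇒ N(4)-Boc-spermidine 4 + bromoacetyl bromide 5; 4 ⇒ spermidine 1.
4. No ring is formed at any stage; both arene rings are bought intact in phosphonium salt 7.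

Assumption: the target has no stereocentres, so "single enantiomer" is read as the single (E,E)-isomer, isolated as the free base.

**Step 1**
Reactants: 1 spermidine
Product: 4 N(4)-Boc-spermidine (tert-butyl N-(4-aminobutyl)-N-(3-aminopropyl)carbamate), via bis(trifluoroacetamide) 2 (not isolated), via N(4)-Boc bis(trifluoroacetamide) 3 (not isolated)
Conditions: CF3CO2Et (2.1 equiv), MeOH, −78 → 0 °C; then Boc2O (1.2 equiv), 0 °C → rt; then conc. aq. NH3, rt, 16 h
Reagents that add atoms: di-tert-butyl dicarbonate CC(C)(C)OC(=O)OC(=O)OC(C)(C)C; ethyl trifluoroacetate CCOC(=O)C(F)(F)F (its atoms stay only in 2 and 3)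
Why: Ester aminolysis by ethyl trifluoroacetate is selective for the two primary amines, Boc2O then caps the remaining N(4), and aqueous ammonia cleaves the labile trifluoroacetamides but not the carbamate (chemoselective acylation / carbamate formation / ammonolysis; no stereocentre).

**Step 2**
Reactants: 4 N(4)-Boc-spermidine; 5 bromoacetyl bromide
Product: 6 N(4)-Boc-N(1),N(8)-bis(bromoacetyl)spermidine (tert-butyl N-[4-(2-bromoacetamido)butyl]-N-[3-(2-bromoacetamido)propyl]carbamate)
Conditions: 5 (2.2 equiv), CH2Cl2 / sat. aq. NaHCO3, 0 °C, 1 h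
Reagents that add atoms: none
Why: Schotten–Baumann N-acylation of the two primary amines is far faster than any reaction at the carbamate nitrogen, and the Boc group prevents N(4) from alkylating the new C–Br bonds; this installs two enolonium equivalents (no stereocentre).

**Step 3**
Reactants: 6 N(4)-Boc-N(1),N(8)-bis(bromoacetyl)spermidine; 7 (4-methoxybenzyl)triphenylphosphonium chloride
Product: 10 N(4)-Boc-N(1),N(8)-bis[(E)-4-methoxycinnamoyl]spermidine, via ylide 8 (not isolated), via bis(phosphonium) dibromide 9 (not isolated)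
Conditions: 7 (4.6 equiv), NaN(SiMe3)2 (4.4 equiv), THF, 0 °C, 30 min; then 6, −78 °C → rt, 2 h; then 65 °C, 6 h
Reagents that add atoms: none
Why: Proposed new method: the semi-stabilised ylide 8 (conjugate acid pKa about 18, too weak a base to deprotonate the amide N–H) alkylates each bromoacetamide carbon by SN2 to give the β-phosphonio amide 9; a second equivalent of 8 then removes an amide α-proton and PPh3 leaves (retro-phospha-Michael, E1cB-type), giving the conjugated alkene as the thermodynamically favoured (E)-isomer from the conformer with aryl and carboxamide anti. The closest known reaction is the alkylation of alkylidenephosphoranes with α-halo esters followed by Hofmann-type loss of PPh3 (Bestmann-type olefination), here extended to a secondary α-bromoamide and run twice in one molecule.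

**Step 4**
Reactants: 10 N(4)-Boc-N(1),N(8)-bis[(E)-4-methoxycinnamoyl]spermidine
Product: 11 N(1),N(8)-bis[(E)-4-coumaroyl]spermidine (target)
Conditions: BBr3 (9 equiv), CH2Cl2, −78 °C → rt, 12 h; H2O, 0 °C; aq. NaHCO3 to pH 9
Reagents that add atoms: none
Why: BBr3 complexes the ether oxygens and bromide displaces methyl (Lewis-acid aryl methyl ether cleavage) while also cleaving the tert-butyl carbamate; the secondary amides and (E)-cinnamoyl alkenes tolerate these conditions, and hydrolytic work-up frees the phenols and the amine (no stereocentre; alkene geometry unchanged).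

**Compound list**
1 | spermidine | NCCCCNCCCN | starting material
2 | N(1),N(8)-bis(trifluoroacetyl)spermidine | O=C(NCCCCNCCCNC(=O)C(F)(F)F)C(F)(F)F | intermediate
3 | N(4)-Boc-N(1),N(8)-bis(trifluoroacetyl)spermidine | CC(C)(C)OC(=O)N(CCCCNC(=O)C(F)(F)F)CCCNC(=O)C(F)(F)F | intermediate
4 | N(4)-Boc-spermidine | CC(C)(C)OC(=O)N(CCCCN)CCCN | intermediate
5 | bromoacetyl bromide | O=C(Br)CBr | starting material
6 | N(4)-Boc-N(1),N(8)-bis(bromoacetyl)spermidine | CC(C)(C)OC(=O)N(CCCCNC(=O)CBr)CCCNC(=O)CBr | intermediate
7 | (4-methoxybenzyl)triphenylphosphonium chloride | COc1ccc(C[P+](c2ccccc2)(c2ccccc2)c2ccccc2)cc1.[Cl-] | starting material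
8 | (4-methoxybenzylidene)triphenylphosphorane | COc1ccc(C=P(c2ccccc2)(c2ccccc2)c2ccccc2)cc1 | intermediate
9 | N(4)-Boc-N(1),N(8)-bis[3-(4-methoxyphenyl)-3-(triphenylphosphonio)propanoyl]spermidine dibromide (diastereomer mixture, both centres destroyed in the same step) | COc1ccc(C(CC(=O)NCCCCN(CCCNC(=O)CC(c2ccc(OC)cc2)[P+](c2ccccc2)(c2ccccc2)c2ccccc2)C(=O)OC(C)(C)C)[P+](c2ccccc2)(c2ccccc2)c2ccccc2)cc1.[Br-].[Br-] | intermediate
10 | N(4)-Boc-N(1),N(8)-bis[(E)-4-methoxycinnamoyl]spermidine | COc1ccc(/C=C/C(=O)NCCCCN(CCCNC(=O)/C=C/c2ccc(OC)cc2)C(=O)OC(C)(C)C)cc1 | intermediate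
11 | N(1),N(8)-bis[(E)-4-coumaroyl]spermidine | O=C(/C=C/c1ccc(O)cc1)NCCCCNCCCNC(=O)/C=C/c1ccc(O)cc1 | target

**Totals**
Total step count: 4. Longest linear sequence: 4 (1 → 4 → 6 → 10 → 11).

**Steps most likely to fail, with fallbacks**

Step 3 (highest risk). The amide α-C–H is much less acidic than that of an ester, so 9 may stall as its ylide instead of losing PPh3, and double alkylation of one ylide carbon could compete. The fallback keeps the same polarity-reversed C–C bond but makes it on an ester, where the alkylation/elimination is established, and forms the amides afterwards. It sets out from 4 and uses ylide 8 made from 7 as in step 3. Ylide 8 (2.1 equiv) and methyl bromoacetate in THF, 0 °C → reflux, give, through [3-methoxy-1-(4-methoxyphenyl)-3-oxopropyl]triphenylphosphonium bromide F1 (not isolated), methyl (E)-3-(4-methoxyphenyl)prop-2-enoate F2. LiOH in THF/H2O followed by HCl gives (E)-3-(4-methoxyphenyl)prop-2-enoic acid F3. F3 (2.1 equiv) is then coupled with 4 (EDC·HCl, HOBt, iPr2NEt, DMF, rt), and the route is rejoined at 10.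

Step 4. BBr3 acting on a substrate that still carries the Boc group releases tert-butyl cation next to two electron-rich arenes, and HBr could add to the alkenes. The fallback splits the global deprotection into two mechanistically different operations. It sets out from 10: TFA/CH2Cl2 (1:4) with anisole at rt, then basic work-up, removes only the Boc group and gives N(1),N(8)-bis[(E)-4-methoxycinnamoyl]spermidine F4. Nucleophilic O-demethylation of F4 by SN2 at methyl with NaSEt (6 equiv) in DMF at 120 °C, followed by neutralisation, returns to the route at 11. Any thiolate conjugate adduct reverts at this temperature.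

Step 1. The three-operation one-pot may give incomplete selectivity or leave trifluoroacetamide on a polar diamine that is hard to purify. The fallback uses isolable, crystalline imide intermediates and sets out from 1. N-Ethoxycarbonylphthalimide (2.0 equiv, CH2Cl2, rt) converts only the primary amines and gives N(1),N(8)-bis(phthaloyl)spermidine F5. Boc2O and Et3N give N(4)-Boc-N(1),N(8)-bis(phthaloyl)spermidine F6. Hydrazinolysis (N2H4·H2O, EtOH, reflux) returns to the route at 4.

**Further compounds**
F1 | step 3 | [3-methoxy-1-(4-methoxyphenyl)-3-oxopropyl]triphenylphosphonium bromide | COC(=O)CC(c1ccc(OC)cc1)[P+](c1ccccc1)(c1ccccc1)c1ccccc1.[Br-]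
F2 | step 3 | methyl (E)-3-(4-methoxyphenyl)prop-2-enoate | COC(=O)/C=C/c1ccc(OC)cc1
F3 | step 3 | (E)-3-(4-methoxyphenyl)prop-2-enoic acid | OC(=O)/C=C/c1ccc(OC)cc1
F4 | step 4 | N(1),N(8)-bis[(E)-4-methoxycinnamoyl]spermidine | COc1ccc(/C=C/C(=O)NCCCCNCCCNC(=O)/C=C/c2ccc(OC)cc2)cc1
F5 | step 1 | N(1),N(8)-bis(phthaloyl)spermidine | O=C1c2ccccc2C(=O)N1CCCCNCCCN1C(=O)c2ccccc2C1=O
F6 | step 1 | N(4)-Boc-N(1),N(8)-bis(phthaloyl)spermidine | O=C1c2ccccc2C(=O)N1CCCCN(CCCN1C(=O)c2ccccc2C1=O)C(=O)OC(C)(C)C
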